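Monday's run shows the order of events at −25 °C: substrate falls, the intermediate rises behind it, then the target, and the isomer of the product appears after that. Its last readings sum to 100 %, and Thursday's substrate stalls once 20.2 mM has gone against 21 mM of partner charged, so substrate and partner are taken to react one to one.

| flask | substrate | partner | second reagent | temperature | remark | time |
|---|---|---|---|---|---|---|
| Monday's | 13 mM | 21 mM | 18 mM | −25 °C | run made earlier |  |
| Thursday's | 30 mM | 21 mM | 18 mM | 5 °C | run made earlier |  |
| Saturday's | 20 mM | 42 mM | 18 mM | −25 °C | run made earlier |  |
| larch | 20 mM | 21.0 mM | 18.0 mM | 30 °C |  | 3.0 min |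
| maple | 20 mM | 21.0 mM | 18.0 mM | −20 °C |  | 3.0 min |
| birch | 20 mM | 21.0 mM | 18.0 mM | 5 °C |  | 3.0 min |

Monday's run (percent of the substrate charged)

| time / min | intermediate / % | target / % | isomer of the product / % | substrate / % |
|---|---|---|---|---|
| 0.200 | 17.3 | 1.0 | 0 | 81.0 |
| 0.333 | 23.6 | 2.8 | 0.1 | 72.4 |
| 0.500 | 29.9 | 6.0 | 1.6 | 63.6 |
| 0.833 | 35.7 | 11.5 | 4.0 | 48.9 |
| 1.33 | 37.0 | 15.7 | 11.4 | 34.6 |
| 2.50 | 30.8 | 17.6 | 33.9 | 18.0 |

Thursday's run (percent of the substrate charged)

| time / s | intermediate / % | target / % | isomer of the product / % | substrate / % |
|---|---|---|---|---|
| 10.0 | 25.7 | 10.2 | 17.4 | 49.4 |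
| 15.0 | 22.5 | 10.1 | 25.3 | 40.9 |
| 25.0 | 18.5 | 12.0 | 34.2 | 35.6 |
| 40.0 | 15.5 | 12.0 | 41.0 | 32.5 |

Saturday's run (percent of the substrate charged)

| time / min | intermediate / % | target / % | isomer of the product / % | substrate / % |
|---|---|---|---|---|
| 0.200 | 29.5 | 2.8 | 0 | 67.7 |
| 0.667 | 50.4 | 12.9 | 5.0 | 32.4 |
| 1.00 | 50.9 | 18.0 | 9.5 | 20.0 |
| 1.50 | 48.4 | 19.0 | 21.7 | 10.6 |
| 2.50 | 38.5 | 16.8 | 40.5 | 3.1 |

(scatter of a reading: 0.5 percentage points)

- the earlier runs were read with a standard deviation of 0.5 percentage points

- which of these there is most of at the end, counted by the substrate in it, larch (isomer of the product / target / substrate / intermediate)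
- which of these there is most of at the end, counted by the substrate in it, maple (isomer of the product / target / substrate / intermediate)
- which of these there is most of at the end, counted by the substrate in it, birch (isomer of the product / target / substrate / intermediate)
- how much there is at the end of the one of these that leads, in percent of the substrate charged: larch
- how much there is at the end of the one of these that leads, in percent of the substrate charged: maple
- how much there is at the end of the one of these that leads, in percent of the substrate charged: birch

The quantity carried here is k, the second-order rate constant of substrate with partner. Let Δ be the charged excess of partner over substrate, which one-to-one use keeps constant. Then the logarithm of the growth of the partner-to-substrate ratio equals kΔt. Monday's last reading gives 0.0503 /mM/min. Saturday's reading at 1.50 min, with 42 mM of partner, gives 0.0512 /mM/min, so the law survives a change of charge. Thursday's reading at 15.0 s gives 0.429 /mM/min. A straight line of ln k against temperature, a rough interpolation, puts maple at −20 °C at 0.0719 /mM/min, the feed constant.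

By this reckoning, maple's substrate falls to half of its charge after 0.647 min, well inside the 3.0 min asked. Saturday's first readings, with 29.5 % of intermediate against 2.8 % of target, show intermediate ahead of target early in that run.

The middle is a crossing. Between 1.33 min and 2.50 min in Monday's run the target gains 1.9 points while the isomer of the product gains far more, 22 points. So by then, in Monday's run, target is used about as fast as it is made, and it has become a passage to the isomer.

At the end this reckoning leaves 16.5 % of maple's substrate, with 4.30 mM of partner beside it. The second reagent is the limiting reagent of the recipe, and its charge covers 90.0 % of the substrate. That is more than the 83.5 % of substrate reckoned as consumed, so this reckoning keeps maple's products under that cap at that time.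

The forecast names the isomer of the product as leader in larch at 67 % (58 % to 75 %), in maple at 49 % (41 % to 56 %) and in birch at 68 % (62 % to 74 %). For maple it writes “substrate about 16%, intermediate about 21%, products about 62%, isomer about 49%”, so the reckoning above stands slightly higher on substrate.

In larch the target leads at the end with 50.5 %, and the isomer of the product stands at 39.5 %.

In maple the isomer of the product leads with 53.7 %.

In birch the isomer of the product leads with 68.4 %.

    substrate + partner → intermediate (k = 1.24 /M/s, Ea = 40.0 kJ/mol)
    second reagent + intermediate → target (k = 1.20 /M/s, Ea = 47.0 kJ/mol)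
    target ⇌ isomer of the product (K = 19.4, k = 0.0337 /s, Ea = 61.0 kJ/mol, ΔH = −41.0 kJ/mol)
    (constants at −20 °C)

Maple's substrate stands at 16.0 %, against the 16.5 % reckoned from 0.0719 /mM/min. A neighbouring flask repeats maple with 5.0 mM of substrate, which makes the partner 4.20 equiv to the substrate. There Δ is 16.0 mM, and the same k leaves 2.43 % of its substrate. That flask ends with 2.2 % of substrate and 75.4 % of the isomer of the product.

The numbers in the tables were computed from invented constants; noise was put on by code.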